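## The problem

CNP0114537.0 (34) is a linear phlorotannin-type hexamer: six benzene rings joined only through five diaryl ether oxygens, with sixteen free hydroxyls and no stereocentre. The task is therefore one of oxygenation pattern and of the order in which the ether bonds are made. Reading from the phloroglucinol end, ring A is a 2,4,6-trihydroxyphenyl ether, rings B and D are 1,4-dioxygenated with hydroxyls on C3 and C5, rings C and E are 1,2-dioxygenated with hydroxyls on C3, C4 and C5, and ring F is a 3,4,5-trihydroxyphenyl ether. Each of the five ether bonds ends on one side at an aromatic carbon flanked by two oxygen-bearing carbons (ring A C2, ring B C4, ring C C2, ring D C4, ring E C2), which is where arylation of a phenoxide is slowest. With no stereocentre there is nothing to relay; control must come from where leaving groups and latent hydroxyls sit in the building blocks. The free pyrogallol and phloroglucinol units oxidise readily in air, above all in base, so every hydroxyl has to stay masked until the last step and the unmasking has to be acidic and non-oxidising. The feature that opens a non-classical route is ring B. Its oxygens on C1, C3 and C5 form the meta pattern that a vinylketene and an ynol ether deliver, and the fourth oxygen on C4 can ride in on the cyclobutenone, so C1–C2 can come from a ring A ethynyl ether and C3–C6 from a 4-aryloxy-3-ethoxycyclobutenone.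

## Retrosynthesis

**Unmasking.** Target 34 is traced back to hexamer 33 by cutting fifteen alkyl–oxygen bonds: fourteen methyl ethers and the ethyl ether on ring B C5, the ring B C3 hydroxyl being already free. Methyl ethers are preferred to benzyl ethers because every building block is then a catalogue methoxyarene and no hydroxyl ever has to be told from another. One Lewis-acid dealkylation treats methyl and ethyl alike, so the unsymmetrical OH/OEt pair left on ring B by the ring-forming step needs no adjustment. The forward reaction must leave the five diaryl ether bonds intact and end in acid.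

**Ring B.** Ring B of 33 is cut across C2–C3 and C1–C6 into cyclobutenone 19 and ethynyl ether 28. Cyclobutenone 19 supplies ring B C3–C6 and carries the complete C–D–E–F chain on the C4 oxygen; 28 supplies ring B C1–C2 with ring A on oxygen. The neighbouring cuts are the two ether bonds of ring B (ring C oxygen to ring B C4, ring B oxygen to ring A C2); each ends at a doubly flanked aromatic carbon and would need a copper coupling on a tetramer or pentamer. The benzannulation makes neither bond, because both oxygens are attached beforehand to the carbons that become ring B. The precursors are a tetramer and a monomer, so this is also the convergent cut. Carrying the whole D–E–F segment as spectator, and not a placeholder on ring D, means no aryl ether has to be made after ring B exists. The forward reaction must deliver one regiochemistry in a ketene–alkyne cycloaddition.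

**Ring A ethynyl ether.** The O–C(sp) bond of 28 is cut back to (E)-dichlorovinyl ether 25, and 25 to 2,4,6-trimethoxyphenol 22 and trichloroethylene 23. Phenol 22 comes from 2,4,6-trimethoxybenzaldehyde 20 by oxidative excision of the formyl carbon. The hindered ring A oxygen is thus bonded to a small two-carbon electrophile, not to an aromatic ring. The forward steps must tolerate a very electron-rich, oxidisable phenol and give an alkyne that is used soon after it is made.

**Cyclobutenone.** The four-membered ring of 19 is cut into ethoxyacetylene 16 and the aryloxyketene derived from acid 15. Acid 15 goes back through ester 14 to tetramer phenol 12 and methyl bromoacetate 13. The crowded ring C oxygen to ring B C4 bond is therefore an ordinary phenol alkylation at an sp3 carbon. The ketene cycloaddition must place the aryloxy group on C4 and the ethoxy group on C3, which the polarity of 16 ensures.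

**Ring C.** Phenol 12 is cut at its hydroxyl to aldehyde 10, and 10 at the ring D oxygen to ring C C2 bond into trimer phenol 9 and 2-bromo-3,4,5-trimethoxybenzaldehyde 2. In 2 the bromine marks ring C C2 and the formyl group both activates that carbon and is the latent ring C C1 hydroxyl, so the 1,2-dioxygenation next to three methoxy groups is fixed by the reagent. Phenol 9 has no ortho substituent, so this coupling is the easy kind.

**Ring D.** Phenol 9 is cut to aldehyde 7, and 7 at the ring E oxygen to ring D C4 bond into dimer phenol 5 and 4-bromo-3,5-dimethoxybenzaldehyde 6. The para formyl group of 6 activates the bromide and becomes the ring D C1 hydroxyl. This is the one doubly flanked aryl carbon that the route attacks with a phenoxide, and it does so early, on small, cheap partners.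

**Rings E and F.** Phenol 5 is cut to aldehyde 3, and 3 into 3,4,5-trimethoxyphenol 1 and a second molecule of 2. The logic is the same as for ring C, and 1 is unhindered.

## Roads not taken

**Alternative 1:** The cut removes both ether bonds of ring E at once. Ring E would enter as 1,2-dichloro-3,4,5-trimethoxybenzene A2. After η6-coordination of A2 to a CpRu+ fragment (from [CpRu(MeCN)3]PF6), both chlorides become SNAr leaving groups; the phenoxide of 4-(benzyloxy)-2,6-dimethoxyphenol A3 and then that of 1 would be introduced in one pot, and photolysis would release trimer A1. Hydrogenolysis of A1 would give phenol 9 of the present route.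
- Merits: the doubly flanked ring D oxygen is arylated under mild SNAr conditions, where step 3 here is a hot copper coupling of the most hindered kind. On that bond this road is the better one. Two ether bonds also form in one operation.
- Weak points: the two chlorides of A2 differ only in their outer neighbour (H against OMe), so the order of attack is not enforced by the substrate and wrong-way or double substitution would give isomers that are hard to separate. Ruthenium is stoichiometric, and neither A2 nor A3 is a stock compound.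
- Comparison: it ends at 9 in about the same number of steps as steps 1–4 and leaves rings A–C and their two hindered ethers untouched. The chosen plan sets against it ether regiochemistry fixed by the Br/CHO positions of 2 and 6, no stoichiometric precious metal, and a ring B construction that avoids substitution at a flanked aryl carbon.

**Alternative 2:** The cut is the ring E C1–C2 bond, ring E being grown from dimethyl squarate A6. Addition of a cis β-aryloxyvinyl nucleophile to A6 and O-methylation would give cyclobutenone A5. Heating A5 should give a dienylketene by 4π opening, and 6π closure would form ring E as phenol A4 (rings D–E, free hydroxyl on ring E C2).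
- Merits: thermal ring expansion of 4-alkenyl-4-alkoxycyclobutenones is an established reaction type, so this ring-forming step is on firmer ground than the benzannulation chosen here. The ring D oxygen to ring E bond is made as a vinyl ether before the ring exists.
- Weak points: the pentaoxygenated ring E is available ready-made in 2, so building it costs several steps for a ring that two steps supply here. The free hydroxyl of A4, flanked by a methoxy and an aryloxy group, must then be arylated with an unactivated, electron-rich ring F halide. Rings A–C remain to be solved.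
- Comparison: more reliable in its key step but longer, and it spends its ring construction on the ring that least needs it.

**Alternative 3:** The cut is the ring A C2–C3 bond. Base-mediated Claisen cyclisation of diketo ester A8, with C6 attacking the ester carbon, would close ring A as triol A7 (rings A–B).
- Merits: like the chosen plan it makes a hindered ether (ring A C2–O) by simple alkylation before the ring exists. It uses only classical carbonyl chemistry and avoids a heat-sensitive ynol ether or ketene; in that respect it is the safer road.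
- Weak points: C6 is the least acidic of the three enolisable positions of A8, so a polyanion is needed and enol O-acylation to a hydroxypyrone competes. A7 carries three free hydroxyls that must be remasked. After debenzylation of A7 the hardest bond of the molecule (ring B C4 oxygen to ring C) still has to be made from a doubly flanked phenol and an unactivated ring C halide.
- Comparison: it solves the ring A ether, which the chosen plan handles equally simply in step 11, and leaves unsolved the ring B C4 ether, which the benzannulation settles together with it.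

Key step: step 13

## Route

Remark on conventions: rings are lettered A to F from the phloroglucinol end. Ring B is numbered with C1 on the ring A oxygen and C4 on the ring C oxygen. Ar is the C–D–E–F aryl group of phenol 12, that is 2-{3,5-dimethoxy-4-[3,4,5-trimethoxy-2-(3,4,5-trimethoxyphenoxy)phenoxy]phenoxy}-3,4,5-trimethoxyphenyl. The free hexadecaphenol 34 is assumed to be handled under argon as the neutral compound.

Step 1
Reactants: 1 3,4,5-trimethoxyphenol; 2 2-bromo-3,4,5-trimethoxybenzaldehyde
Product: 3 3,4,5-trimethoxy-2-(3,4,5-trimethoxyphenoxy)benzaldehyde (rings E–F)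
Conditions: CuI (10 mol %), picolinic acid (20 mol %), K3PO4, DMSO, 90 °C
Reagents that add atoms: none
Why: Ullmann diaryl ether coupling of an unhindered, electron-rich phenoxide with a bromide activated by its ortho formyl group; the Br/CHO positions of 2 fix the ring E oxygenation pattern.

Step 2
Reactants: 3 3,4,5-trimethoxy-2-(3,4,5-trimethoxyphenoxy)benzaldehyde
Product: 5 3,4,5-trimethoxy-2-(3,4,5-trimethoxyphenoxy)phenol, via aryl formate 4 (not isolated)
Conditions: mCPBA, CH2Cl2, 0 °C → rt; then K2CO3 (cat.), MeOH, rt
Reagents that add atoms: mCPBA, O=C(OO)c1cccc(Cl)c1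
Why: Baeyer–Villiger (Dakin-type) oxidation of an electron-rich benzaldehyde, aryl migration being favoured by the ortho aryloxy and para methoxy donors; formate 4 is methanolysed to the phenol.

Step 3
Reactants: 5 3,4,5-trimethoxy-2-(3,4,5-trimethoxyphenoxy)phenol; 6 4-bromo-3,5-dimethoxybenzaldehyde
Product: 7 3,5-dimethoxy-4-[3,4,5-trimethoxy-2-(3,4,5-trimethoxyphenoxy)phenoxy]benzaldehyde (rings D–E–F)
Conditions: CuI (20 mol %), picolinic acid (40 mol %), K3PO4, DMSO, 100 °C
Reagents that add atoms: none
Why: Ullmann diaryl ether coupling at a bromide activated by the para formyl group; this is the most hindered coupling of the route (bromide between two methoxy groups, ortho-substituted phenol), and the picolinic acid ligand system is suited to hindered partners.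

Step 4
Reactants: 7 3,5-dimethoxy-4-[3,4,5-trimethoxy-2-(3,4,5-trimethoxyphenoxy)phenoxy]benzaldehyde
Product: 9 3,5-dimethoxy-4-[3,4,5-trimethoxy-2-(3,4,5-trimethoxyphenoxy)phenoxy]phenol, via aryl formate 8 (not isolated)
Conditions: mCPBA, CH2Cl2, 0 °C → rt; then K2CO3 (cat.), MeOH, rt
Reagents that add atoms: mCPBA, O=C(OO)c1cccc(Cl)c1
Why: Baeyer–Villiger (Dakin-type) oxidation; ring D has the substitution pattern of 3,4,5-trimethoxybenzaldehyde, for which aryl migration to the formate is the normal course.

Step 5
Reactants: 9 3,5-dimethoxy-4-[3,4,5-trimethoxy-2-(3,4,5-trimethoxyphenoxy)phenoxy]phenol; 2 2-bromo-3,4,5-trimethoxybenzaldehyde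
Product: 10 2-{3,5-dimethoxy-4-[3,4,5-trimethoxy-2-(3,4,5-trimethoxyphenoxy)phenoxy]phenoxy}-3,4,5-trimethoxybenzaldehyde (rings C–D–E–F, ArCHO)
Conditions: CuI (10 mol %), picolinic acid (20 mol %), K3PO4, DMSO, 90 °C
Reagents that add atoms: none
Why: Ullmann diaryl ether coupling as in step 1; phenol 9 has no ortho substituent and the bromide is activated by the ortho formyl group.

Step 6
Reactants: 10 2-{3,5-dimethoxy-4-[3,4,5-trimethoxy-2-(3,4,5-trimethoxyphenoxy)phenoxy]phenoxy}-3,4,5-trimethoxybenzaldehyde
Product: 12 2-{3,5-dimethoxy-4-[3,4,5-trimethoxy-2-(3,4,5-trimethoxyphenoxy)phenoxy]phenoxy}-3,4,5-trimethoxyphenol (ArOH), via aryl formate 11 (not isolated)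
Conditions: mCPBA, CH2Cl2, 0 °C → rt; then K2CO3 (cat.), MeOH, rt
Reagents that add atoms: mCPBA, O=C(OO)c1cccc(Cl)c1
Why: Baeyer–Villiger (Dakin-type) oxidation as in step 2, with the same ortho aryloxy and para methoxy donors on the migrating ring.

Step 7
Reactants: 12 ArOH; 13 methyl bromoacetate
Product: 14 methyl 2-(aryloxy)acetate, ArOCH2CO2Me
Conditions: K2CO3, acetone, reflux
Reagents that add atoms: none
Why: Williamson ether synthesis on a reactive primary α-halo ester; the two carbons introduced become ring B C4 and C3, so the crowded ring C oxygen to ring B C4 bond is made as an sp3 C–O bond.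

Step 8
Reactants: 14 methyl 2-(aryloxy)acetate
Product: 15 2-(aryloxy)acetic acid, ArOCH2CO2H
Conditions: LiOH, THF/MeOH/H2O, rt; then 1 M HCl
Reagents that add atoms: lithium hydroxide, [Li+].[OH-]
Why: Ester saponification; aryl methyl ethers and diaryl ethers are inert to aqueous hydroxide at room temperature.

Step 9
Reactants: 15 2-(aryloxy)acetic acid; 16 ethoxyacetylene
Product: 19 rac-4-(aryloxy)-3-ethoxycyclobut-2-en-1-one, via acid chloride 17 (not isolated), via aryloxyketene 18 (not isolated)
Conditions: 1-chloro-N,N,2-trimethylprop-1-en-1-amine (Ghosez reagent), CH2Cl2, 0 °C → rt; then added slowly to 16 (5 equiv), Et3N, CH2Cl2, 0 °C → rt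
Reagents that add atoms: none
Why: Neutral acid chloride formation avoids acylation of the electron-rich rings; Et3N dehydrochlorination gives ketene 18, and the known [2+2] cycloaddition of ketenes with ethoxyacetylene (terminal alkyne carbon to the ketene carbonyl carbon) gives the 3-ethoxycyclobutenone with the aryloxy group on C4. The C4 stereocentre is formed racemic and is erased in step 13.

Step 10
Reactants: 20 2,4,6-trimethoxybenzaldehyde
Product: 22 2,4,6-trimethoxyphenol, via 2,4,6-trimethoxyphenyl formate 21 (not isolated)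
Conditions: mCPBA, CH2Cl2, 0 °C; then K2CO3 (cat.), MeOH, rt, argon
Reagents that add atoms: mCPBA, O=C(OO)c1cccc(Cl)c1
Why: Baeyer–Villiger (Dakin-type) oxidation of a benzaldehyde with two ortho and one para methoxy donors; the air-sensitive phenol is used directly.

Step 11
Reactants: 22 2,4,6-trimethoxyphenol; 23 trichloroethylene
Product: 25 2-{[(E)-1,2-dichloroethenyl]oxy}-1,3,5-trimethoxybenzene, via dichloroacetylene 24 (not isolated)
Conditions: K2CO3, DMF, 70 °C, argon
Reagents that add atoms: none
Why: Known vinylic substitution of phenols on trichloroethylene by elimination–addition: base forms 24 in low concentration, the phenoxide adds and anti protonation gives the (E)-dichlorovinyl ether; the hindered ring A oxygen meets only a linear two-carbon electrophile.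

Step 12
Reactants: 25 2-{[(E)-1,2-dichloroethenyl]oxy}-1,3,5-trimethoxybenzene
Product: 28 2-ethynyloxy-1,3,5-trimethoxybenzene, via chloroethynyl ether 26 (not isolated), via lithium acetylide 27 (not isolated)
Conditions: n-BuLi (2.3 equiv), THF, −78 → −40 °C; then H2O, −78 → 0 °C; used at once as a solution
Reagents that add atoms: none
Why: Established ynol ether synthesis from 1,2-dichlorovinyl ethers: dehydrochlorination to 26, lithium–chlorine exchange to 27 and protonation; the low temperature keeps butyllithium from metalating the ring between two methoxy groups.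

Step 13
Reactants: 19 rac-4-(aryloxy)-3-ethoxycyclobut-2-en-1-one; 28 2-ethynyloxy-1,3,5-trimethoxybenzene
Product: 33 2-(aryloxy)-3-ethoxy-5-(2,4,6-trimethoxyphenoxy)phenol (hexamer with free hydroxyl on ring B C3 and ethoxy on ring B C5), via vinylketene 29 (not isolated), via vinylcyclobutenone 30 (not isolated), via dienylketene 31 (not isolated), via cyclohexadienone 32 (not isolated)
Conditions: 28 (2.5 equiv), toluene, 80 °C → 110 °C, argon, sealed tube
Reagents that add atoms: none
Why: Proposed new method: heating should open 19 by conrotatory 4π electrocyclic ring opening (aryloxy group rotating outward) to vinylketene 29, whose ketene carbon is attacked by the unsubstituted, nucleophilic carbon of ynol ether 28, and polar [2+2] closure gives the four-membered ring of vinylcyclobutenone 30. A second 4π opening gives dienylketene 31, and thermal disrotatory 6π electrocyclisation joins the ketene carbon to the aryloxy-bearing terminus, closing the six-membered ring B as cyclohexadienone 32, which enolises to phenol 33 with the ketene oxygen as the C3 hydroxyl. Net, the ring B C2–C3 and C1–C6 bonds are new. The closest known reaction type is the Danheiser benzannulation of cyclobutenones with alkoxyacetylenes to resorcinol monoethers; untested are the 3-alkoxy-4-aryloxy substitution of the cyclobutenone and an aryl in place of an alkyl ynol ether. The reasoning for both is that the C4 aryloxy donor lowers the barrier of the first ring opening that the vinylogous-ester character of 19 raises, and that an aryl ynol ether has no β-hydrogen for retro-ene loss of ketene, so it can be heated in excess. No stereocentre is created: the sp3 centres of 19, 30 and 32 vanish on aromatisation, and the alkene geometries of 29 and 31 can equilibrate through reversible ring closure. The selectivity needed is the regiochemistry of the ketene–alkyne cycloaddition, secured by the polarity of the ynol ether (oxygen-bearing carbon to the ketene α-carbon), which places the ring A oxygen para to the ring C oxygen.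

Step 14
Reactants: 33 2-(aryloxy)-3-ethoxy-5-(2,4,6-trimethoxyphenoxy)phenol
Product: 34 CNP0114537.0, 2-{3,5-dihydroxy-4-[3,4,5-trihydroxy-2-(3,5-dihydroxy-4-{3,4,5-trihydroxy-2-(3,4,5-trihydroxyphenoxy)phenoxy}phenoxy)phenoxy]phenoxy}benzene-1,3,5-triol
Conditions: BBr3 (excess), CH2Cl2, −78 °C → rt; MeOH then H2O at 0 °C, argon
Reagents that add atoms: none
Why: Lewis-acid cleavage of aryl methyl and aryl ethyl ethers by BBr3 through bromide attack at the alkyl carbon; diaryl ether bonds offer no such carbon and survive, and the acidic, non-oxidising medium protects the pyrogallol and phloroglucinol units.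

## Compound list

1 | 3,4,5-trimethoxyphenol (ring F) | COc1cc(O)cc(OC)c1OC | starting material
2 | 2-bromo-3,4,5-trimethoxybenzaldehyde (rings E and C) | COc1cc(C=O)c(Br)c(OC)c1OC | starting material
3 | 3,4,5-trimethoxy-2-(3,4,5-trimethoxyphenoxy)benzaldehyde | O=Cc1cc(OC)c(OC)c(OC)c1Oc1cc(OC)c(OC)c(OC)c1 | intermediate
4 | 3,4,5-trimethoxy-2-(3,4,5-trimethoxyphenoxy)phenyl formate (not isolated) | O=COc1cc(OC)c(OC)c(OC)c1Oc1cc(OC)c(OC)c(OC)c1 | intermediate
5 | 3,4,5-trimethoxy-2-(3,4,5-trimethoxyphenoxy)phenol | Oc1cc(OC)c(OC)c(OC)c1Oc1cc(OC)c(OC)c(OC)c1 | intermediate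
6 | 4-bromo-3,5-dimethoxybenzaldehyde (ring D) | COc1cc(C=O)cc(OC)c1Br | starting material
7 | 3,5-dimethoxy-4-[3,4,5-trimethoxy-2-(3,4,5-trimethoxyphenoxy)phenoxy]benzaldehyde | O=Cc1cc(OC)c(Oc2cc(OC)c(OC)c(OC)c2Oc2cc(OC)c(OC)c(OC)c2)c(OC)c1 | intermediate
8 | 3,5-dimethoxy-4-[3,4,5-trimethoxy-2-(3,4,5-trimethoxyphenoxy)phenoxy]phenyl formate (not isolated) | O=COc1cc(OC)c(Oc2cc(OC)c(OC)c(OC)c2Oc2cc(OC)c(OC)c(OC)c2)c(OC)c1 | intermediate
9 | 3,5-dimethoxy-4-[3,4,5-trimethoxy-2-(3,4,5-trimethoxyphenoxy)phenoxy]phenol | Oc1cc(OC)c(Oc2cc(OC)c(OC)c(OC)c2Oc2cc(OC)c(OC)c(OC)c2)c(OC)c1 | intermediate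
10 | 2-{3,5-dimethoxy-4-[3,4,5-trimethoxy-2-(3,4,5-trimethoxyphenoxy)phenoxy]phenoxy}-3,4,5-trimethoxybenzaldehyde (ArCHO) | O=Cc1cc(OC)c(OC)c(OC)c1Oc1cc(OC)c(Oc2cc(OC)c(OC)c(OC)c2Oc2cc(OC)c(OC)c(OC)c2)c(OC)c1 | intermediate
11 | aryl formate ArOCHO of 10 (not isolated) | O=COc1cc(OC)c(OC)c(OC)c1Oc1cc(OC)c(Oc2cc(OC)c(OC)c(OC)c2Oc2cc(OC)c(OC)c(OC)c2)c(OC)c1 | intermediate
12 | 2-{3,5-dimethoxy-4-[3,4,5-trimethoxy-2-(3,4,5-trimethoxyphenoxy)phenoxy]phenoxy}-3,4,5-trimethoxyphenol (ArOH) | Oc1cc(OC)c(OC)c(OC)c1Oc1cc(OC)c(Oc2cc(OC)c(OC)c(OC)c2Oc2cc(OC)c(OC)c(OC)c2)c(OC)c1 | intermediate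
13 | methyl bromoacetate | COC(=O)CBr | starting material
14 | methyl 2-(aryloxy)acetate, ArOCH2CO2Me | COC(=O)COc1cc(OC)c(OC)c(OC)c1Oc1cc(OC)c(Oc2cc(OC)c(OC)c(OC)c2Oc2cc(OC)c(OC)c(OC)c2)c(OC)c1 | intermediate
15 | 2-(aryloxy)acetic acid, ArOCH2CO2H | OC(=O)COc1cc(OC)c(OC)c(OC)c1Oc1cc(OC)c(Oc2cc(OC)c(OC)c(OC)c2Oc2cc(OC)c(OC)c(OC)c2)c(OC)c1 | intermediate
16 | ethoxyacetylene | CCOC#C | starting material
17 | 2-(aryloxy)acetyl chloride, ArOCH2COCl (not isolated) | ClC(=O)COc1cc(OC)c(OC)c(OC)c1Oc1cc(OC)c(Oc2cc(OC)c(OC)c(OC)c2Oc2cc(OC)c(OC)c(OC)c2)c(OC)c1 | intermediate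
18 | aryloxyketene, ArOCH=C=O (not isolated) | O=C=COc1cc(OC)c(OC)c(OC)c1Oc1cc(OC)c(Oc2cc(OC)c(OC)c(OC)c2Oc2cc(OC)c(OC)c(OC)c2)c(OC)c1 | intermediate
19 | rac-4-(aryloxy)-3-ethoxycyclobut-2-en-1-one | CCOC1=CC(=O)C1Oc1cc(OC)c(OC)c(OC)c1Oc1cc(OC)c(Oc2cc(OC)c(OC)c(OC)c2Oc2cc(OC)c(OC)c(OC)c2)c(OC)c1 | intermediate
20 | 2,4,6-trimethoxybenzaldehyde | COc1cc(OC)c(C=O)c(OC)c1 | starting material
21 | 2,4,6-trimethoxyphenyl formate (not isolated) | O=COc1c(OC)cc(OC)cc1OC | intermediate
22 | 2,4,6-trimethoxyphenol | Oc1c(OC)cc(OC)cc1OC | intermediate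
23 | trichloroethylene | ClC=C(Cl)Cl | starting material
24 | dichloroacetylene (not isolated) | ClC#CCl | intermediate
25 | 2-{[(E)-1,2-dichloroethenyl]oxy}-1,3,5-trimethoxybenzene | Cl/C=C(/Cl)Oc1c(OC)cc(OC)cc1OC | intermediate
26 | 2-(chloroethynyloxy)-1,3,5-trimethoxybenzene (not isolated) | ClC#COc1c(OC)cc(OC)cc1OC | intermediate
27 | lithium (2,4,6-trimethoxyphenoxy)acetylide (not isolated) | [Li]C#COc1c(OC)cc(OC)cc1OC | intermediate
28 | 2-ethynyloxy-1,3,5-trimethoxybenzene (ring A ethynyl ether) | C#COc1c(OC)cc(OC)cc1OC | intermediate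
29 | (3Z)-4-(aryloxy)-3-ethoxybuta-1,3-dien-1-one, vinylketene, geometry as expected from outward rotation (not isolated) | O=C=C/C(OCC)=C/Oc1cc(OC)c(OC)c(OC)c1Oc1cc(OC)c(Oc2cc(OC)c(OC)c(OC)c2Oc2cc(OC)c(OC)c(OC)c2)c(OC)c1 | intermediate
30 | rac-4-[(Z)-2-(aryloxy)-1-ethoxyethenyl]-3-(2,4,6-trimethoxyphenoxy)cyclobut-2-en-1-one (not isolated) | O=C1C=C(Oc2c(OC)cc(OC)cc2OC)C1/C(OCC)=C/Oc1cc(OC)c(OC)c(OC)c1Oc1cc(OC)c(Oc2cc(OC)c(OC)c(OC)c2Oc2cc(OC)c(OC)c(OC)c2)c(OC)c1 | intermediate
31 | (3E,5Z)-6-(aryloxy)-5-ethoxy-3-(2,4,6-trimethoxyphenoxy)hexa-1,3,5-trien-1-one, dienylketene in its cyclising geometry (not isolated) | O=C=C/C(Oc1c(OC)cc(OC)cc1OC)=C\C(OCC)=C\Oc1cc(OC)c(OC)c(OC)c1Oc1cc(OC)c(Oc2cc(OC)c(OC)c(OC)c2Oc2cc(OC)c(OC)c(OC)c2)c(OC)c1 | intermediate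
32 | rac-6-(aryloxy)-5-ethoxy-3-(2,4,6-trimethoxyphenoxy)cyclohexa-2,4-dien-1-one (not isolated) | O=C1C=C(Oc2c(OC)cc(OC)cc2OC)C=C(OCC)C1Oc1cc(OC)c(OC)c(OC)c1Oc1cc(OC)c(Oc2cc(OC)c(OC)c(OC)c2Oc2cc(OC)c(OC)c(OC)c2)c(OC)c1 | intermediate
33 | 2-(aryloxy)-3-ethoxy-5-(2,4,6-trimethoxyphenoxy)phenol (A–B–C–D–E–F hexamer, ring B C3 OH and C5 OEt) | CCOc1cc(Oc2c(OC)cc(OC)cc2OC)cc(O)c1Oc1cc(OC)c(OC)c(OC)c1Oc1cc(OC)c(Oc2cc(OC)c(OC)c(OC)c2Oc2cc(OC)c(OC)c(OC)c2)c(OC)c1 | intermediate
34 | CNP0114537.0, 2-{3,5-dihydroxy-4-[3,4,5-trihydroxy-2-(3,5-dihydroxy-4-{3,4,5-trihydroxy-2-(3,4,5-trihydroxyphenoxy)phenoxy}phenoxy)phenoxy]phenoxy}benzene-1,3,5-triol | Oc1cc(O)c(Oc2cc(O)c(Oc3cc(O)c(O)c(O)c3Oc3cc(O)c(Oc4cc(O)c(O)c(O)c4Oc4cc(O)c(O)c(O)c4)c(O)c3)c(O)c2)c(O)c1 | target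

## Step count and risks

Total: 14 steps. Longest linear sequence: 11 steps (steps 1–9, 13 and 14); the ring A branch (steps 10–12) joins at step 13.

**Step 13 (key step, proposed new method).** The likely failure is that the vinylketene forms but is not intercepted. The aryl ynol ether is a weaker nucleophile than an alkyl one and the doubly donor-substituted ketene a weaker electrophile, so ketene dimerisation, acylation of the product phenol by the ketene, or slow decomposition on prolonged heating can take over. Reversed cycloaddition regiochemistry is the lesser concern. The fallback uses only the copper coupling and Dakin chemistry already proven in steps 1–6. It sets out from phenol 12, which is coupled with bromide 6 (CuI, picolinic acid, K3PO4, DMSO) to the pentamer aldehyde 3,5-dimethoxy-4-(aryloxy)benzaldehyde F1. Oxidation with mCPBA gives aryl formate F2, and methanolysis gives 3,5-dimethoxy-4-(aryloxy)phenol F3, which is ring B with its C1 hydroxyl free and unhindered. A second coupling with 6 gives the hexamer aldehyde 4-[3,5-dimethoxy-4-(aryloxy)phenoxy]-3,5-dimethoxybenzaldehyde F4, whose formyl group sits para on ring A. Oxidation to aryl formate F5 and methanolysis give 4-[3,5-dimethoxy-4-(aryloxy)phenoxy]-3,5-dimethoxyphenol F6, and BBr3 cleavage of its sixteen methyl ethers returns to the route at 34. The price is two more couplings at doubly flanked bromides on large phenols, which the benzannulation is meant to avoid.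

**Step 3.** The likely failure is slow substitution at the bromide flanked by two methoxy groups, with hydrodebromination of 6 and oxidative loss of phenol 5 competing at the temperature needed. The fallback reverses the polarity of the bond so that the hindered partner is the phenol, which copper-mediated boronic acid arylation tolerates even with two ortho substituents. It sets out from 5, which is converted with Tf2O and pyridine into 3,4,5-trimethoxy-2-(3,4,5-trimethoxyphenoxy)phenyl trifluoromethanesulfonate F7. Miyaura borylation (B2pin2, PdCl2(dppf), KOAc, dioxane) gives the pinacol boronate F8, and NaIO4/NH4OAc cleavage gives [3,4,5-trimethoxy-2-(3,4,5-trimethoxyphenoxy)phenyl]boronic acid F9. Chan–Lam–Evans coupling of F9 with commercial 4-hydroxy-3,5-dimethoxybenzaldehyde (Cu(OAc)2, pyridine, molecular sieves, CH2Cl2, air) returns to the route at 7.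

**Step 9.** The likely failure is consumption of ketene 18 before ethoxyacetylene traps it, by self-condensation or by acylation of the neighbouring electron-rich ring C, and hydrolysis of the vinylogous ester 19 on silica. The fallback sets out from acid 15 and generates the ketene in the same way, but in the presence of the much more nucleophilic 1,1-diethoxyethene, to give rac-2-(aryloxy)-3,3-diethoxycyclobutan-1-one F10. Elimination of ethanol towards the unsubstituted methylene (neutral alumina, or catalytic acid in toluene with removal of ethanol) returns to the route at 19.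

**Step 12.** The likely failure is loss of the terminal aryl ethynyl ether by oligomerisation or hydration during concentration and chromatography, and to a lesser degree ring lithiation by excess butyllithium. The fallback sets out from 25; acetylide 27 is quenched with Me3SiCl instead of water to give trimethyl[(2,4,6-trimethoxyphenoxy)ethynyl]silane F11, a C-protected ynol ether that can be purified and stored. Fluoride (Bu4NF, THF, 0 °C) immediately before the benzannulation releases the alkyne and returns to the route at 28, which is taken into step 13 without concentration.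

**Step 14.** The likely failure is incomplete cleavage across fifteen ethers, giving partly methylated mixtures, and oxidative degradation of the hexadecaphenol during aqueous work-up and chromatography. The fallback sets out from 33: the crude BBr3 product is acetylated (Ac2O, pyridine) to the hexadeca-O-acetate of the target F12, which is stable and can be purified on silica and checked for complete dealkylation. Acid methanolysis (anhydrous HCl in degassed MeOH) returns to the route at 34 without exposing it to base.

## Further compounds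

F1 | step 13 | 3,5-dimethoxy-4-(aryloxy)benzaldehyde (rings B–C–D–E–F) | O=Cc1cc(OC)c(Oc2cc(OC)c(OC)c(OC)c2Oc2cc(OC)c(Oc3cc(OC)c(OC)c(OC)c3Oc3cc(OC)c(OC)c(OC)c3)c(OC)c2)c(OC)c1
F2 | step 13 | 3,5-dimethoxy-4-(aryloxy)phenyl formate | O=COc1cc(OC)c(Oc2cc(OC)c(OC)c(OC)c2Oc2cc(OC)c(Oc3cc(OC)c(OC)c(OC)c3Oc3cc(OC)c(OC)c(OC)c3)c(OC)c2)c(OC)c1
F3 | step 13 | 3,5-dimethoxy-4-(aryloxy)phenol | Oc1cc(OC)c(Oc2cc(OC)c(OC)c(OC)c2Oc2cc(OC)c(Oc3cc(OC)c(OC)c(OC)c3Oc3cc(OC)c(OC)c(OC)c3)c(OC)c2)c(OC)c1
F4 | step 13 | 4-[3,5-dimethoxy-4-(aryloxy)phenoxy]-3,5-dimethoxybenzaldehyde | O=Cc1cc(OC)c(Oc2cc(OC)c(Oc3cc(OC)c(OC)c(OC)c3Oc3cc(OC)c(Oc4cc(OC)c(OC)c(OC)c4Oc4cc(OC)c(OC)c(OC)c4)c(OC)c3)c(OC)c2)c(OC)c1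
F5 | step 13 | 4-[3,5-dimethoxy-4-(aryloxy)phenoxy]-3,5-dimethoxyphenyl formate | O=COc1cc(OC)c(Oc2cc(OC)c(Oc3cc(OC)c(OC)c(OC)c3Oc3cc(OC)c(Oc4cc(OC)c(OC)c(OC)c4Oc4cc(OC)c(OC)c(OC)c4)c(OC)c3)c(OC)c2)c(OC)c1
F6 | step 13 | 4-[3,5-dimethoxy-4-(aryloxy)phenoxy]-3,5-dimethoxyphenol | Oc1cc(OC)c(Oc2cc(OC)c(Oc3cc(OC)c(OC)c(OC)c3Oc3cc(OC)c(Oc4cc(OC)c(OC)c(OC)c4Oc4cc(OC)c(OC)c(OC)c4)c(OC)c3)c(OC)c2)c(OC)c1
F7 | step 3 | 3,4,5-trimethoxy-2-(3,4,5-trimethoxyphenoxy)phenyl trifluoromethanesulfonate | O=S(=O)(Oc1cc(OC)c(OC)c(OC)c1Oc1cc(OC)c(OC)c(OC)c1)C(F)(F)F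
F8 | step 3 | 4,4,5,5-tetramethyl-2-[3,4,5-trimethoxy-2-(3,4,5-trimethoxyphenoxy)phenyl]-1,3,2-dioxaborolane | CC1(C)OB(OC1(C)C)c1cc(OC)c(OC)c(OC)c1Oc1cc(OC)c(OC)c(OC)c1
F9 | step 3 | [3,4,5-trimethoxy-2-(3,4,5-trimethoxyphenoxy)phenyl]boronic acid | OB(O)c1cc(OC)c(OC)c(OC)c1Oc1cc(OC)c(OC)c(OC)c1
F10 | step 9 | rac-2-(aryloxy)-3,3-diethoxycyclobutan-1-one | CCOC1(OCC)CC(=O)C1Oc1cc(OC)c(OC)c(OC)c1Oc1cc(OC)c(Oc2cc(OC)c(OC)c(OC)c2Oc2cc(OC)c(OC)c(OC)c2)c(OC)c1
F11 | step 12 | trimethyl[(2,4,6-trimethoxyphenoxy)ethynyl]silane | C[Si](C)(C)C#COc1c(OC)cc(OC)cc1OC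
F12 | step 14 | hexadeca-O-acetate of CNP0114537.0 | CC(=O)Oc1cc(OC(C)=O)c(Oc2cc(OC(C)=O)c(Oc3cc(OC(C)=O)c(OC(C)=O)c(OC(C)=O)c3Oc3cc(OC(C)=O)c(Oc4cc(OC(C)=O)c(OC(C)=O)c(OC(C)=O)c4Oc4cc(OC(C)=O)c(OC(C)=O)c(OC(C)=O)c4)c(OC(C)=O)c3)c(OC(C)=O)c2)c(OC(C)=O)c1
A1 | alternative 1 | 5-(benzyloxy)-1,3-dimethoxy-2-[3,4,5-trimethoxy-2-(3,4,5-trimethoxyphenoxy)phenoxy]benzene (rings D–E–F) | COc1cc(Oc2c(Oc3c(OC)cc(OCc4ccccc4)cc3OC)cc(OC)c(OC)c2OC)cc(OC)c1OC
A2 | alternative 1 | 1,2-dichloro-3,4,5-trimethoxybenzene | COc1cc(Cl)c(Cl)c(OC)c1OC
A3 | alternative 1 | 4-(benzyloxy)-2,6-dimethoxyphenol | COc1cc(OCc2ccccc2)cc(OC)c1O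
A4 | alternative 2 | 6-[4-(benzyloxy)-2,6-dimethoxyphenoxy]-2,3,4-trimethoxyphenol (rings D–E) | Oc1c(OC)c(OC)c(OC)cc1Oc1c(OC)cc(OCc2ccccc2)cc1OC
A5 | alternative 2 | rac-4-{(Z)-2-[4-(benzyloxy)-2,6-dimethoxyphenoxy]ethenyl}-2,3,4-trimethoxycyclobut-2-en-1-one | COC1=C(OC)C(OC)(/C=C\Oc2c(OC)cc(OCc3ccccc3)cc2OC)C1=O
A6 | alternative 2 | dimethyl squarate | COC1=C(OC)C(=O)C1=O
A7 | alternative 3 | 2-[4-(benzyloxy)-3,5-dimethoxyphenoxy]benzene-1,3,5-triol (rings A–B) | Oc1cc(O)c(Oc2cc(OC)c(OCc3ccccc3)c(OC)c2)c(O)c1
A8 | alternative 3 | methyl 6-[4-(benzyloxy)-3,5-dimethoxyphenoxy]-3,5-dioxohexanoate | COC(=O)CC(=O)CC(=O)COc1cc(OC)c(OCc2ccccc2)c(OC)c1
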